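**Plan**

- Retrosynthesis: the two C7–O acetyl bonds are cut first, then the two C7–CH3 bonds, which leaves a 6,7,8-trione in each ring. The triones go back by redox to 6,7,8-trihydroxyisoquinolinium rings, whose N2–C1 and N2–C3 bonds are cut to butane-1,4-diamine and two o-alkynylbenzaldehydes. Last come the aryl–alkyne bond and the C9=C10 and C11=C12 alkenes of the side chain.
- Enabling feature: in each 2H-isoquinoline-6,8-dione ring, C7 is a tertiary carbinol carbon between the C6 and C8 carbonyls. Both are vinylogous amides of N2 (C8 through C8a=C1, C6 through C5=C4a–C4=C3). Without its methyl group, C7 is the central and only strongly electrophilic carbonyl of a vicinal tricarbonyl.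
- Forward: the side chain is built from (S)-2-methylbutan-1-ol by two olefinations to a dienyne. The arene comes from 5-bromo-1,2,3-trimethoxybenzene by formylation, chlorination and methyl-to-MOM exchange, and is joined to the chain by Sonogashira coupling. Both pyridine rings then close together on the diamine, followed by deprotection, oxidation to the bis-trione, double methylation and acetylation.
- Stereochemistry: C13/C13′ (S) come from the chiral pool. Both side-chain alkenes are E, from a stabilised ylide and a phosphonate. C7/C7′ (S) come from catalyst-controlled methyl transfer to the Re face of each C7 carbonyl.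

Key step: step 10

Remark 1: with C5–Cl present the CIP order at C7 is O > C6 > C8 > CH3, so the target is 7S,7′S and methyl must enter on the Re face of each C7 carbonyl. Which ligand antipode does this is fixed beforehand on a monomeric N-butyl model trione.

Remark 2: 2-(triphenylphosphoranylidene)propanal, diethyl [3-(trimethylsilyl)prop-2-yn-1-yl]phosphonate and both antipodes of the prolinol ligand are taken as catalogue reagents.

**Route**

Step 1
Reactants: 1 (S)-2-methylbutan-1-ol
Product: 3 (2E,4S)-2,4-dimethylhex-2-enal, via (S)-2-methylbutanal 2 (not isolated)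
Conditions: TEMPO (1 mol %), KBr (10 mol %), aq. NaOCl (1.1 equiv), NaHCO3, CH2Cl2, 0 °C; dried organic phase, then Ph3P=C(Me)CHO (1.2 equiv), CH2Cl2/toluene, sealed tube, 70 °C
Reagents that add atoms: 2-(triphenylphosphoranylidene)propanal, CC(C=O)=P(c1ccccc1)(c1ccccc1)c1ccccc1
Why: Anelli oxidation gives the configurationally labile aldehyde without base or isolation, and Wittig olefination with the formyl-stabilised ylide should give the trisubstituted E-enal, the C4 stereocentre being carried over unchanged from 1.

Step 2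
Reactants: 3 (2E,4S)-2,4-dimethylhex-2-enal
Product: 5 (3E,5E,7S)-5,7-dimethylnona-3,5-dien-1-yne, via C-silylated dienyne 4 (not isolated)
Conditions: (EtO)2P(O)CH2C≡CSiMe3 (1.3 equiv), LiHMDS (1.25 equiv), THF, −78 → 0 °C; then K2CO3 (cat.), MeOH, rt; product kept as a concentrated pentane/ether solution
Reagents that add atoms: diethyl [3-(trimethylsilyl)prop-2-yn-1-yl]phosphonate, CCOP(=O)(CC#C[Si](C)(C)C)OCC
Why: Horner–Wadsworth–Emmons olefination with the preformed propargyl phosphonate anion is an established E-selective entry to conjugated enynes (no free amide base remains to deprotonate the γ-stereocentre), and carbonate-catalysed methanolysis of the C–Si bond frees the terminal alkyne.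

Step 3
Reactants: 6 5-bromo-1,2,3-trimethoxybenzene
Product: 7 6-bromo-2,3,4-trimethoxybenzaldehyde
Conditions: Cl2CHOMe (1.5 equiv), TiCl4 (2.2 equiv), CH2Cl2, −10 → 0 °C; then ice/aq. HCl
Reagents that add atoms: dichloromethyl methyl ether, COC(Cl)Cl; water, O
Why: Rieche formylation of an electron-rich arene whose two free positions are equivalent and each ortho to a methoxy group, so only one aldehyde can form.

Step 4
Reactants: 7 6-bromo-2,3,4-trimethoxybenzaldehyde
Product: 8 6-bromo-5-chloro-2,3,4-trimethoxybenzaldehyde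
Conditions: NCS (1.1 equiv), TFA (10 mol %), MeCN, 50 °C, dark
Reagents that add atoms: N-chlorosuccinimide, O=C1CCC(=O)N1Cl
Why: electrophilic aromatic chlorination at the single remaining ring C–H, which is ortho and para to methoxy groups and meta to the aldehyde, puts the future C5 chlorine in place before any alkene is present.

Step 5
Reactants: 8 6-bromo-5-chloro-2,3,4-trimethoxybenzaldehyde
Product: 9 6-bromo-5-chloro-2,3,4-trihydroxybenzaldehyde
Conditions: BBr3 (4.5 equiv), CH2Cl2, −78 °C → rt; then H2O, 0 °C; Ar
Reagents that add atoms: none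
Why: BBr3 cleavage of aryl methyl ethers is tolerated by aryl aldehydes and aryl halides, and doing it on this simple arene keeps the Lewis acid away from the later polyene.

Step 6
Reactants: 9 6-bromo-5-chloro-2,3,4-trihydroxybenzaldehyde
Product: 10 6-bromo-5-chloro-2,3,4-tris(methoxymethoxy)benzaldehyde
Conditions: MOMCl (4.5 equiv), iPr2NEt (6 equiv), Bu4NI (cat.), CH2Cl2, 0 → 40 °C, Ar
Reagents that add atoms: chloromethyl methyl ether, COCCl
Why: O-alkylation of the three phenols with MOMCl gives acetal ethers that survive Pd/Cu/amine and Ag(I) and later leave in mild methanolic HCl, which the side chain should tolerate.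

Step 7
Reactants: 10 6-bromo-5-chloro-2,3,4-tris(methoxymethoxy)benzaldehyde; 5 (3E,5E,7S)-5,7-dimethylnona-3,5-dien-1-yne (1.3 equiv)
Product: 11 5-chloro-6-[(3E,5E,7S)-5,7-dimethylnona-3,5-dien-1-yn-1-yl]-2,3,4-tris(methoxymethoxy)benzaldehyde
Conditions: PdCl2(PPh3)2 (5 mol %), CuI (10 mol %), Et3N/DMF 1:3, degassed, 65 °C
Reagents that add atoms: none
Why: Sonogashira coupling, in which the ortho-formyl group activates the C–Br bond for oxidative addition while a triphenylphosphine catalyst should leave the C–Cl bond untouched.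

Step 8
Reactants: 11 alkynylbenzaldehyde (2.1 equiv); 12 butane-1,4-diamine (1.0 equiv)
Product: 15 butane-linked bis(5-chloro-3-dienyl-6,7,8-trihydroxyisoquinolinium) dichloride, via bis-aldimine 13 (not isolated), via bis(1-methoxy-1,2-dihydroisoquinoline) 14 (not isolated)
Conditions: 3 Å MS, MeOH/CH2Cl2 2:1, rt; AgOTf (10 mol %), 40 °C; then HCl (1.25 M in MeOH), 40 °C; Ar throughout; trituration with Et2O
Reagents that add atoms: hydrogen chloride, Cl
Why: condensation gives the E,E-bis-aldimine, and Ag(I)-catalysed 6-endo-dig attack of each imine nitrogen on its alkyne (protodemetallation and C1 capture by methanol) is the established aza-annulation of o-alkynylbenzaldimines; methanolic HCl then ionises both N,O-acetals to aromatic isoquinolinium rings, removes the six MOM groups and precipitates silver as AgCl before the pyrogallol units are unmasked.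

Step 9
Reactants: 15 bis(trihydroxyisoquinolinium) dichloride
Product: 16 butane-linked bis(5-chloro-3-dienylisoquinoline-6,7,8(2H)-trione)
Conditions: Ag2O (8 equiv), powdered 4 Å MS, MeCN/CH2Cl2, rt, dark, Ar; filtration through Celite; toluene azeotrope
Reagents that add atoms: none
Why: silver(I) oxide oxidation of a catechol/pyrogallol unit to the o-quinone level under anhydrous conditions, in which the oxide also removes HCl as AgCl so that the neutral 6-oxo form results, and C5–Cl blocks the ring position through which hydroxy-o-quinones usually couple.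

Step 10
Reactants: 16 bis-trione; 17 dimethylzinc
Product: 18 (7S,7′S)-butane-linked bis(5-chloro-3-dienyl-7-hydroxy-7-methylisoquinoline-6,8(2H,7H)-dione)
Conditions: Me2Zn (8 equiv, toluene), diphenyl(1-methylpyrrolidin-2-yl)methanol (40 mol %, antipode as fixed in Remark 1), toluene/CH2Cl2, −40 → −20 °C, slow addition of 16; then pH 7 aqueous buffer
Reagents that add atoms: dimethylzinc (17), C[Zn]C
Why: Proposed new method: the zinc amino-alkoxide formed from the ligand and Me2Zn should chelate the O7/O8 edge of each trione while its alkoxide oxygen activates a second Me2Zn, which transfers methyl to C7 through a bimetallic cyclic transition state; the closest known chemistry is the ligand-accelerated enantioselective addition of Me2Zn to α-keto esters, isatins and 1,2-diketones, together with the central-carbonyl preference of nucleophiles for vicinal tricarbonyls. No ring is closed; two C7–CH3 bonds and two tertiary carbinol centres are formed. Site selectivity rests on the substrate: C6 and C8 are vinylogous amides of N2 and barely electrophilic, so C7 is the only ketone Me2Zn should attack, and no copper is present to open conjugate pathways. Facial selectivity is controlled by the ligand: O8 is more Lewis basic than O6, which is doubly vinylogous and flanked by C5–Cl, so a single O7/O8 chelate should form and the ligand then shields one face, the required sense being Re-face delivery (O > C6 > C8) to give 7S. The two ends are remote and react independently, so the catalyst acts twice and a wrong-face event ends mainly in the 7R,7′S diastereomer, to be removed by chromatography. Slow addition at low temperature is meant to keep the uncatalysed background addition below the ligand-accelerated one.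

Step 11
Reactants: 18 (7S,7′S)-bis-carbinol
Product: 19 Penazaphilone I
Conditions: Ac2O (6 equiv), DMAP (0.5 equiv), Et3N (8 equiv), CH2Cl2, 0 °C → rt
Reagents that add atoms: acetic anhydride, CC(=O)OC(C)=O
Why: DMAP-catalysed acylation of the tertiary α-ketol hydroxyls is the usual way a C7 acetate is placed on azaphilone cores, and the quaternary C7 centres cannot epimerise.

**Compound list**

1 | (S)-2-methylbutan-1-ol | CC[C@H](C)CO | starting material
2 | (S)-2-methylbutanal (not isolated) | CC[C@H](C)C=O | intermediate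
3 | (2E,4S)-2,4-dimethylhex-2-enal | CC[C@H](C)/C=C(C)/C=O | intermediate
4 | trimethyl[(3E,5E,7S)-5,7-dimethylnona-3,5-dien-1-yn-1-yl]silane (not isolated) | CC[C@H](C)/C=C(C)/C=C/C#C[Si](C)(C)C | intermediate
5 | (3E,5E,7S)-5,7-dimethylnona-3,5-dien-1-yne | CC[C@H](C)/C=C(C)/C=C/C#C | intermediate
6 | 5-bromo-1,2,3-trimethoxybenzene | COc1cc(Br)cc(OC)c1OC | starting material
7 | 6-bromo-2,3,4-trimethoxybenzaldehyde | COc1cc(Br)c(C=O)c(OC)c1OC | intermediate
8 | 6-bromo-5-chloro-2,3,4-trimethoxybenzaldehyde | COc1c(Cl)c(Br)c(C=O)c(OC)c1OC | intermediate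
9 | 6-bromo-5-chloro-2,3,4-trihydroxybenzaldehyde | Oc1c(Cl)c(Br)c(C=O)c(O)c1O | intermediate
10 | 6-bromo-5-chloro-2,3,4-tris(methoxymethoxy)benzaldehyde | COCOc1c(Cl)c(Br)c(C=O)c(OCOC)c1OCOC | intermediate
11 | 5-chloro-6-[(3E,5E,7S)-5,7-dimethylnona-3,5-dien-1-yn-1-yl]-2,3,4-tris(methoxymethoxy)benzaldehyde | CC[C@H](C)/C=C(C)/C=C/C#Cc1c(Cl)c(OCOC)c(OCOC)c(OCOC)c1C=O | intermediate
12 | butane-1,4-diamine | NCCCCN | starting material
13 | (E,E)-N,N′-butane-1,4-diylbis(1-{5-chloro-6-[(3E,5E,7S)-5,7-dimethylnona-3,5-dien-1-yn-1-yl]-2,3,4-tris(methoxymethoxy)phenyl}methanimine) (not isolated) | CC[C@H](C)/C=C(C)/C=C/C#Cc1c(Cl)c(OCOC)c(OCOC)c(OCOC)c1/C=N/CCCC/N=C/c1c(OCOC)c(OCOC)c(OCOC)c(Cl)c1C#C/C=C/C(C)=C/[C@@H](C)CC | intermediate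
14 | 2,2′-(butane-1,4-diyl)bis{5-chloro-3-[(1E,3E,5S)-3,5-dimethylhepta-1,3-dien-1-yl]-1-methoxy-6,7,8-tris(methoxymethoxy)-1,2-dihydroisoquinoline}, C1 epimers (not isolated) | CC[C@H](C)/C=C(C)/C=C/C1=Cc2c(Cl)c(OCOC)c(OCOC)c(OCOC)c2C(OC)N1CCCCN1C(OC)c2c(OCOC)c(OCOC)c(OCOC)c(Cl)c2C=C1/C=C/C(C)=C/[C@@H](C)CC | intermediate
15 | 2,2′-(butane-1,4-diyl)bis{5-chloro-3-[(1E,3E,5S)-3,5-dimethylhepta-1,3-dien-1-yl]-6,7,8-trihydroxyisoquinolin-2-ium} dichloride | CC[C@H](C)/C=C(C)/C=C/c1cc2c(Cl)c(O)c(O)c(O)c2c[n+]1CCCC[n+]1cc2c(O)c(O)c(O)c(Cl)c2cc1/C=C/C(C)=C/[C@@H](C)CC.[Cl-].[Cl-] | intermediate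
16 | 2,2′-(butane-1,4-diyl)bis{5-chloro-3-[(1E,3E,5S)-3,5-dimethylhepta-1,3-dien-1-yl]isoquinoline-6,7,8(2H)-trione} | CC[C@H](C)/C=C(C)/C=C/C1=CC2=C(Cl)C(=O)C(=O)C(=O)C2=CN1CCCCN1C=C2C(=O)C(=O)C(=O)C(Cl)=C2C=C1/C=C/C(C)=C/[C@@H](C)CC | intermediate
17 | dimethylzinc | C[Zn]C | starting material
18 | (7S,7′S)-2,2′-(butane-1,4-diyl)bis{5-chloro-3-[(1E,3E,5S)-3,5-dimethylhepta-1,3-dien-1-yl]-7-hydroxy-7-methylisoquinoline-6,8(2H,7H)-dione} | CC[C@H](C)/C=C(C)/C=C/C1=CC2=C(Cl)C(=O)[C@@](C)(O)C(=O)C2=CN1CCCCN1C=C2C(=O)[C@](C)(O)C(=O)C(Cl)=C2C=C1/C=C/C(C)=C/[C@@H](C)CC | intermediate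
19 | Penazaphilone I, the 7,7′-diacetate of 18 | CC[C@H](C)/C=C(C)/C=C/C1=CC2=C(Cl)C(=O)[C@@](C)(OC(C)=O)C(=O)C2=CN1CCCCN1C=C2C(=O)[C@](C)(OC(C)=O)C(=O)C(Cl)=C2C=C1/C=C/C(C)=C/[C@@H](C)CC | target

**Count**

Total: 11 steps. Longest linear sequence: 9 steps (steps 3 to 11, from 6); the side-chain branch from 1 needs 7.

**Steps most likely to fail**

Step 10. Facial selectivity may be poor if the O6/O7 chelate competes or if uncatalysed addition keeps pace with the catalysed one. Electron transfer from Me2Zn to the quinone-like trione could also return the enediolate or lead to O-methylation. The fallback uses known chemistry, sets out from 5 and returns at 18: the C7 centre is made by enantioselective oxidative dearomatisation instead of carbonyl addition. 5-Bromo-2-methylresorcinol is ortho-formylated (Vilsmeier) to 6-bromo-2,4-dihydroxy-3-methylbenzaldehyde F1, and Sonogashira coupling with 5 gives 6-dienynyl-2,4-dihydroxy-3-methylbenzaldehyde F2. Copper(I)–sparteine–O2 hydroxylative dearomatisation at the methyl-bearing carbon, followed by cycloisomerisation, gives the (7R)-7-hydroxy-7-methyl azaphilone F3; the sparteine antipode (natural (−)-sparteine or a (+)-sparteine surrogate) is chosen for this sense. NCS chlorination at C5 gives the 5-chloro azaphilone F4, whose descriptor becomes 7S through the priority change. Two equivalents of F4 condense with 12, exchanging the pyran oxygen for nitrogen, to give 18, which is acetylated as in step 11.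

Step 9. The electrophilic trione may over-oxidise or oligomerise on the silver surface, the salt may dissolve poorly, and covalent hydration at C7 would later consume Me2Zn. The fallback sets out from 15 and returns at 16: homogeneous periodate oxidation in buffered aqueous acetonitrile, in which hydration is accepted and the bis(7,7-dihydroxy) hydrate F5 is isolated as the storage form usual for vicinal tricarbonyls. F5 is dehydrated by azeotropic distillation from toluene (or over P2O5 in vacuo) directly before step 10 to give 16.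

Step 8. The second annulation may stall after the first, the imines may be cleaved by methanol before cyclisation, or 5-exo closure may compete. The fallback sets out from 11 and returns at 15: the ring is closed with ammonia and the linker is attached afterwards. Compound 11 with NH3/MeOH and catalytic AgOTf gives 5-chloro-3-dienyl-6,7,8-tris(methoxymethoxy)isoquinoline F6. Two equivalents of F6 are N-alkylated with butane-1,4-diyl bis(trifluoromethanesulfonate) to the hexa-MOM bis-isoquinolinium bis(triflate) F7. Methanolic HCl and passage through a chloride-form anion-exchange resin then give 15.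

Further compounds

F1 | step 10 | 6-bromo-2,4-dihydroxy-3-methylbenzaldehyde | Cc1c(O)cc(Br)c(C=O)c1O
F2 | step 10 | 6-[(3E,5E,7S)-5,7-dimethylnona-3,5-dien-1-yn-1-yl]-2,4-dihydroxy-3-methylbenzaldehyde | CC[C@H](C)/C=C(C)/C=C/C#Cc1cc(O)c(C)c(O)c1C=O
F3 | step 10 | (7R)-3-[(1E,3E,5S)-3,5-dimethylhepta-1,3-dien-1-yl]-7-hydroxy-7-methyl-6H-isochromene-6,8(7H)-dione | CC[C@H](C)/C=C(C)/C=C/C1=CC2=CC(=O)[C@@](C)(O)C(=O)C2=CO1
F4 | step 10 | (7S)-5-chloro-3-[(1E,3E,5S)-3,5-dimethylhepta-1,3-dien-1-yl]-7-hydroxy-7-methyl-6H-isochromene-6,8(7H)-dione | CC[C@H](C)/C=C(C)/C=C/C1=CC2=C(Cl)C(=O)[C@@](C)(O)C(=O)C2=CO1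
F5 | step 9 | 2,2′-(butane-1,4-diyl)bis{5-chloro-3-[(1E,3E,5S)-3,5-dimethylhepta-1,3-dien-1-yl]-7,7-dihydroxyisoquinoline-6,8(2H,7H)-dione} | CC[C@H](C)/C=C(C)/C=C/C1=CC2=C(Cl)C(=O)C(O)(O)C(=O)C2=CN1CCCCN1C=C2C(=O)C(O)(O)C(=O)C(Cl)=C2C=C1/C=C/C(C)=C/[C@@H](C)CC
F6 | step 8 | 5-chloro-3-[(1E,3E,5S)-3,5-dimethylhepta-1,3-dien-1-yl]-6,7,8-tris(methoxymethoxy)isoquinoline | CC[C@H](C)/C=C(C)/C=C/c1cc2c(Cl)c(OCOC)c(OCOC)c(OCOC)c2cn1
F7 | step 8 | 2,2′-(butane-1,4-diyl)bis{5-chloro-3-[(1E,3E,5S)-3,5-dimethylhepta-1,3-dien-1-yl]-6,7,8-tris(methoxymethoxy)isoquinolin-2-ium} bis(trifluoromethanesulfonate) | CC[C@H](C)/C=C(C)/C=C/c1cc2c(Cl)c(OCOC)c(OCOC)c(OCOC)c2c[n+]1CCCC[n+]1cc2c(OCOC)c(OCOC)c(OCOC)c(Cl)c2cc1/C=C/C(C)=C/[C@@H](C)CC.[O-]S(=O)(=O)C(F)(F)F.[O-]S(=O)(=O)C(F)(F)F
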